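## Retrosynthetic overview

1. The 19,6β-γ-lactone is re-closed last (O6 onto C19), once C20 carries its acetate.
2. The C20–OAc bond (key bond) comes from photolysis of a 6β-nitrite: 6β-alkoxyl radical, 1,5-H shift from the 1,3-diaxial C20 methyl, then Cu(II) acetate transfer.
3. The free 6β-OH comes from hydrolytic opening of the 19,6β-lactone of a spiro bis-lactone; the side-chain lactone re-closes on acidification.
4. The spiro-tetrahydrofuran (O9–C13, new stereocentre C13) comes from intramolecular oxa-Michael addition of the 9α-OH onto a 13-en-15,16-olide.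
5. The butenolide comes from singlet-oxygen photooxygenation/NaBH4 reduction of the furan of marrubiin, which supplies the trans-decalin, the γ-lactone and C4, C5, C6, C8, C9, C10. Ring order: butenolide, then spiro-THF, then the 19,6-lactone opened and re-formed.

Assumption: natural marrubiin, the bulk furanolabdane of white horehound sold by natural-product suppliers, is taken as the purchasable chiral starting material.

Notation: labdane numbering; "15,16-olide" means C15(=O)–O–C16H2.

## Route

Step 1
Reactants: 1 marrubiin (9α-hydroxy-15,16-epoxy-8βH-labda-13(16),14-dien-19,6β-olide)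
Product: 5 9α-hydroxylabd-13-ene-15,16:19,6β-diolide (C15-carbonyl butenolide), via furan endoperoxide 2 (not isolated), via hydroxybutenolide 3 (not isolated), via ring-opened hydroxy acid 4 (not isolated)
Conditions: O2, TPP (1 mol %), i-Pr2NEt (5 equiv), hν (white LED), CH2Cl2, −78 °C; then NaBH4, EtOH, −78→0 °C; then 1 M HCl (pH 2), rt
Reagents that add atoms: oxygen (O=O)
Why: Dye-sensitised [4+2] photooxygenation of the 3-alkylfuran followed by hindered-base Kornblum–DeLaMare opening at the unhindered C15–H gives the 16-hydroxy-15-oxo butenolide regioselectively, and borohydride reduction of its open aldehyde form then acid lactonisation returns the C15-carbonyl butenolide; no stereocentre of 1 is touched and C16 becomes CH2.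

Step 2
Reactants: 5 9α-hydroxylabd-13-ene-15,16:19,6β-diolide
Product: 6 (13R)-9α,13-epoxylabdane-15,16:19,6β-diolide
Conditions: KOt-Bu (0.2 equiv), THF, −20→0 °C; AcOH quench
Reagents that add atoms: none
Why: Reversible 5-exo-trig intramolecular oxa-Michael addition of the tertiary 9α-alkoxide to C13 (Thorpe–Ingold-assisted spiro-THF, thermodynamic control); C13 is set by the resident C8/C9/C10 centres, whose flanking C1H2 and C17H3 groups discriminate the two faces only modestly, so 13R is taken by chromatography/crystallisation and the 13S epimer is returned to the same equilibrating conditions.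

Step 3
Reactants: 6 (13R)-9α,13-epoxylabdane-15,16:19,6β-diolide
Product: 9 methyl (13R)-9α,13-epoxy-6β-hydroxy-15,16-olidolabdan-19-oate, via dipotassium bis-seco salt 7 (not isolated), via hydroxy acid lactone 8 (not isolated)
Conditions: KOH (10 equiv), EtOH/H2O 4:1, reflux; 1 M HCl to pH 3, 0 °C→rt; then TMSCHN2, PhMe/MeOH 4:1, 0 °C
Reagents that add atoms: potassium hydroxide ([K+].[OH-]); (trimethylsilyl)diazomethane (C[Si](C)(C)C=[N+]=[N-])
Why: Saponification (acyl–oxygen cleavage, so 6β is retained) opens both lactones, acidification re-closes only the unhindered primary γ-hydroxy acid of the side chain while the 1,3-diaxial 6β-hydroxy-19-acid survives as marrubiinic acid does, and diazoalkane O-methylation caps the hindered C19 acid without touching the alcohol; the β-alkoxy carboxylate cannot undergo retro-Michael, so C13 is safe.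

Step 4
Reactants: 9 methyl (13R)-9α,13-epoxy-6β-hydroxy-15,16-olidolabdan-19-oate
Product: 10 methyl (13R)-9α,13-epoxy-6β-nitrosooxy-15,16-olidolabdan-19-oate
Conditions: NOCl (2 equiv), pyridine, −25 °C, dark
Reagents that add atoms: nitrosyl chloride (O=NCl)
Why: Standard O-nitrosation of the only free hydroxyl (axial 6β-OH), the substrate preparation of the Barton reaction; no carbon centre is affected.

Step 5
Reactants: 10 methyl (13R)-9α,13-epoxy-6β-nitrosooxy-15,16-olidolabdan-19-oate
Product: 12 (13R)-20-acetoxy-9α,13-epoxylabdane-15,16:19,6β-diolide (target), via acetoxy hydroxy ester 11 (not isolated)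
Conditions: hν (365 nm LED), Cu(OAc)2 (3 equiv), pyridine (6 equiv), MeCN/PhH 1:1 (0.02 M), Ar sparge, 10 °C; then (aq. EDTA wash, solvent switch) TsOH·H2O (0.3 equiv), PhMe, 80 °C
Reagents that add atoms: copper(II) acetate (CC(=O)[O-].CC(=O)[O-].[Cu+2])
Why: Proposed new method: copper(II)-intercepted Barton nitrite photolysis used as a δ-C(sp3)–H acetoxylation – n→π* homolysis of the 6β-O–NO bond gives the 6β-alkoxyl radical, which abstracts H from the 1,3-diaxial C20 methyl through a six-membered 1,5-HAT (the geometry of the steroid 6β-nitrite→C19 Barton reaction), and the resulting neopentyl C20 radical, having no β-hydrogen for the usual Cu(II) oxidative elimination, is captured by Cu(OAc)2 and collapses by C–O reductive elimination (acetate ligand transfer) to the C20 acetate while NO is swept out by argon; closest known reaction types are the Barton reaction, Cu(OAc)2-diverted alkoxyl-radical remote desaturation and Kochi oxidative substitution of neopentyl radicals; acid-catalysed transesterification then re-closes the 19,6β-γ-lactone with retention at C6, and no stereocentre is created.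

## Compound list

1 | marrubiin (9α-hydroxy-15,16-epoxy-8βH-labda-13(16),14-dien-19,6β-olide) | C[C@@]12CCC[C@]3(C)C(=O)O[C@H](C[C@@H](C)[C@]1(O)CCc1ccoc1)[C@H]23 | starting material
2 | furan endoperoxide (15,16-epidioxy-15,16-epoxy-9α-hydroxylabd-13-en-19,6β-olide, bridgehead epimers) | C[C@@]12CCC[C@]3(C)C(=O)O[C@H](C[C@@H](C)[C@]1(O)CCC1=CC4OOC1O4)[C@H]23 | intermediate
3 | hydroxybutenolide (9α,16ξ-dihydroxylabd-13-ene-15,16:19,6β-diolide) | C[C@@]12CCC[C@]3(C)C(=O)O[C@H](C[C@@H](C)[C@]1(O)CCC1=CC(=O)OC1O)[C@H]23 | intermediate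
4 | ring-opened hydroxy acid ((13Z)-9α,16-dihydroxy-19,6β-olidolabd-13-en-15-oic acid, carboxylate in the flask) | C[C@@]12CCC[C@]3(C)C(=O)O[C@H](C[C@@H](C)[C@]1(O)CC/C(CO)=C/C(=O)O)[C@H]23 | intermediate
5 | 9α-hydroxylabd-13-ene-15,16:19,6β-diolide | C[C@@]12CCC[C@]3(C)C(=O)O[C@H](C[C@@H](C)[C@]1(O)CCC1=CC(=O)OC1)[C@H]23 | intermediate
6 | (13R)-9α,13-epoxylabdane-15,16:19,6β-diolide | C[C@@]12CCC[C@]3(C)C(=O)O[C@H](C[C@@H](C)[C@]14CC[C@@]1(COC(=O)C1)O4)[C@H]23 | intermediate
7 | dipotassium (13R)-9α,13-epoxy-6β,16-dihydroxylabdane-15,19-dioate | C[C@]12CCC[C@](C)(C(=O)[O-])[C@@H]1[C@H](O)C[C@@H](C)[C@]23CC[C@](CO)(CC(=O)[O-])O3.[K+].[K+] | intermediate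
8 | (13R)-9α,13-epoxy-6β-hydroxy-15,16-olidolabdan-19-oic acid | C[C@]12CCC[C@](C)(C(=O)O)[C@@H]1[C@H](O)C[C@@H](C)[C@]23CC[C@@]2(COC(=O)C2)O3 | intermediate
9 | methyl (13R)-9α,13-epoxy-6β-hydroxy-15,16-olidolabdan-19-oate | C[C@]12CCC[C@](C)(C(=O)OC)[C@@H]1[C@H](O)C[C@@H](C)[C@]23CC[C@@]2(COC(=O)C2)O3 | intermediate
10 | methyl (13R)-9α,13-epoxy-6β-nitrosooxy-15,16-olidolabdan-19-oate | C[C@]12CCC[C@](C)(C(=O)OC)[C@@H]1[C@H](ON=O)C[C@@H](C)[C@]23CC[C@@]2(COC(=O)C2)O3 | intermediate
11 | methyl (13R)-20-acetoxy-9α,13-epoxy-6β-hydroxy-15,16-olidolabdan-19-oate | CC(=O)OC[C@]12CCC[C@](C)(C(=O)OC)[C@@H]1[C@H](O)C[C@@H](C)[C@]23CC[C@@]2(COC(=O)C2)O3 | intermediate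
12 | (13R)-20-acetoxy-9α,13-epoxylabdane-15,16:19,6β-diolide | CC(=O)OC[C@@]12CCC[C@]3(C)C(=O)O[C@H](C[C@@H](C)[C@]14CC[C@@]1(COC(=O)C1)O4)[C@H]23 | target

## Step count and risks

Total step count: 5. Longest linear sequence: 5 (from 1).

Steps most likely to fail:

**Step 5 (proposed new step).** The C20 radical may recombine with NO (oxime), the alkoxyl radical may be reduced back to 9 by Cu(I) (9 is recyclable through step 4), or the 6β,20-ether may form. The fallback uses known chemistry, sets out from 10 and comes back at 12. Irradiate 10 without copper (classical Barton reaction; PhH, 365 nm, then warm in i-PrOH to tautomerise the nitroso dimer) to the C20 aldoxime hydroxy ester F1. Close the lactone first (TsOH, PhMe, 80 °C) to the oxime lactone F2. Deoximate with NaNO2 in aqueous AcOH to the 20-aldehyde lactone F3. Reduce with NaBH4/CeCl3 (MeOH, −40 °C, AcOH quench) to the 20-alcohol lactone F4. Acetylate (Ac2O, pyridine, DMAP) to 12.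

**Step 2.** The equilibrium may stop short, and little intrinsic bias at C13 is expected (perhaps 1:1 to 2:1), so throughput depends on separation and recycling of the 13S epimer. The fallback sets out from 5 and comes back at 6. Silylate the butenolide (TIPSOTf, Et3N, CH2Cl2, 0 °C; the hindered tertiary 9-OH stays free) to the 2-silyloxyfuran F5. Treat it with Tf2NH (1 equiv, CH2Cl2, −78 °C): protonation at C16 gives an O-silylated butenolide cation that the 9α-OH captures at C13 irreversibly. This is a kinetic, cationic vinylogous spirocyclisation in place of anionic equilibration. Aqueous work-up gives 6, with epimer separation as before.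

**Step 3.** The 19,6-lactone may re-close on acidification, or the side-chain lactone may stay open. The fallback sets out from 1 and comes back at 9, opening the lactone before the side chain is built. Saponify marrubiin (KOH, EtOH, reflux) and alkylate the carboxylate (MeI, DMF) to methyl marrubiinate F6. Photooxygenate and reduce as in step 1, passing the endoperoxide F7, the hydroxybutenolide F8 and the ring-opened hydroxy acid F9 without isolation, to the butenolide ester F10. Oxa-Michael cyclisation as in step 2 (cat. KOt-Bu, −20 °C, short time to outrun attack of the 6β-alkoxide on the ester) gives 9 directly.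

## Further compounds

F1 | step 5 | methyl (13R)-9α,13-epoxy-6β-hydroxy-20-(hydroxyimino)-15,16-olidolabdan-19-oate (E/Z) | ON=C[C@]12CCC[C@](C)(C(=O)OC)[C@@H]1[C@H](O)C[C@@H](C)[C@]23CC[C@@]2(COC(=O)C2)O3
F2 | step 5 | (13R)-9α,13-epoxy-20-(hydroxyimino)labdane-15,16:19,6β-diolide (E/Z) | ON=C[C@@]12CCC[C@]3(C)C(=O)O[C@H](C[C@@H](C)[C@]14CC[C@@]1(COC(=O)C1)O4)[C@H]23
F3 | step 5 | (13R)-9α,13-epoxy-20-oxolabdane-15,16:19,6β-diolide | O=C[C@@]12CCC[C@]3(C)C(=O)O[C@H](C[C@@H](C)[C@]14CC[C@@]1(COC(=O)C1)O4)[C@H]23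
F4 | step 5 | (13R)-9α,13-epoxy-20-hydroxylabdane-15,16:19,6β-diolide | OC[C@@]12CCC[C@]3(C)C(=O)O[C@H](C[C@@H](C)[C@]14CC[C@@]1(COC(=O)C1)O4)[C@H]23
F5 | step 2 | 9α-hydroxy-15-(triisopropylsilyloxy)-15,16-epoxylabda-13(16),14-dien-19,6β-olide (2-silyloxyfuran) | C[C@@]12CCC[C@]3(C)C(=O)O[C@H](C[C@@H](C)[C@]1(O)CCc1coc(O[Si](C(C)C)(C(C)C)C(C)C)c1)[C@H]23
F6 | step 3 | methyl marrubiinate (methyl 6β,9α-dihydroxy-15,16-epoxylabda-13(16),14-dien-19-oate) | C[C@]12CCC[C@](C)(C(=O)OC)[C@@H]1[C@H](O)C[C@@H](C)[C@]2(O)CCc1ccoc1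
F7 | step 3 | methyl 15,16-epidioxy-15,16-epoxy-6β,9α-dihydroxylabd-13-en-19-oate (endoperoxide) | C[C@]12CCC[C@](C)(C(=O)OC)[C@@H]1[C@H](O)C[C@@H](C)[C@]2(O)CCC1=CC3OOC1O3
F8 | step 3 | methyl 6β,9α,16ξ-trihydroxy-15,16-olidolabd-13-en-19-oate (hydroxybutenolide) | C[C@]12CCC[C@](C)(C(=O)OC)[C@@H]1[C@H](O)C[C@@H](C)[C@]2(O)CCC1=CC(=O)OC1O
F9 | step 3 | (13Z)-6β,9α,16-trihydroxy-19-methoxy-19-oxolabd-13-en-15-oic acid (ring-opened hydroxy acid) | C[C@]12CCC[C@](C)(C(=O)OC)[C@@H]1[C@H](O)C[C@@H](C)[C@]2(O)CC/C(CO)=C/C(=O)O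
F10 | step 3 | methyl 6β,9α-dihydroxy-15,16-olidolabd-13-en-19-oate (butenolide ester) | C[C@]12CCC[C@](C)(C(=O)OC)[C@@H]1[C@H](O)C[C@@H](C)[C@]2(O)CCC1=CC(=O)OC1
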